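**Plan**

1. Retrosynthesis: remove the 8'-CHO (aryl C–C, last); reopen the 3-methylbutanoyl group as a 2,2-dimethylchroman-4-one (temporary ring); cut the dihydropyran at O–C(spiro) and ArCH2–CH2 (hetero-Diels–Alder) to an o-quinone methide plus (−)-β-pinene; cut the pinane at CH2 bridge–remote bridgehead and at CMe2–near bridgehead back to acyclic geranyl diphosphate.
2. Enabling feature: the carbocyclic half is a 6,6-dimethylbicyclo[3.1.1]heptane whose ten carbons (seven ring atoms, two methyls, the chroman C3' methylene) form a head-to-tail geranyl chain. The CH2 bridge is geranyl C1 and the bridgehead remote from the spiro atom is C6, so a monoterpene cyclase closes exactly this bond.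
3. Forward ring order: six-membered carbocycle, then cyclobutane (one enzymatic step); chromanone mask on phloroglucinol; dihydropyran ring by hetero-Diels–Alder; mask opened; formylation.
4. Stereochemistry: both bridgeheads come from the cyclase acting on an achiral substrate; the spiro centre comes from attack of the heterodiene on the alkene face anti to the gem-dimethyl bridge.
5. Arene regiochemistry: the chromanone ring ties up one oxygen ortho to the ketone, so the pyran oxygen must be the one para to the acyl group; the last free ring position then takes the formyl group.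

Key step: step 2

Assumption: the pinane bridgeheads of the target are those of (1S,5S)-(−)-β-pinene (descriptors become 1R,2R,5S in the spiro compounds because priorities change). The cyclase is taken to be available by heterologous expression and acts as a catalyst. Geranyl numbering (C1 = CH2O carbon, C10 = 3-methyl) is used for the terpene, primed locants for the chroman.

Step 1
Reactants: 1 geranyl chloride [(2E)-1-chloro-3,7-dimethylocta-2,6-diene]
Product: 2 geranyl diphosphate trisammonium salt
Conditions: (n-Bu4N)3HP2O7, MeCN, rt; then Dowex 50WX8 (NH4+ form), aq. NH4HCO3; cellulose chromatography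
Reagents that add atoms: tris(tetrabutylammonium) hydrogen diphosphate, CCCC[N+](CCCC)(CCCC)CCCC.CCCC[N+](CCCC)(CCCC)CCCC.CCCC[N+](CCCC)(CCCC)CCCC.OP(=O)([O-])OP(=O)([O-])[O-]; ammonium hydrogencarbonate, [NH4+].OC(=O)[O-]
Why: SN2 alkylation of the diphosphate trianion by the primary allylic chloride should give the allylic diphosphate without allylic transposition or loss of the E geometry, and cation exchange gives the water-soluble ammonium salt that the enzyme accepts.

Step 2
Reactants: 2 geranyl diphosphate trisammonium salt
Product: 6 (−)-β-pinene [(1S,5S)-6,6-dimethyl-2-methylidenebicyclo[3.1.1]heptane], via linalyl diphosphate 3 (not isolated), via α-terpinyl cation 4 (not isolated), via pinyl cation 5 (not isolated)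
Conditions: recombinant (−)-β-pinene synthase (monoterpene cyclase of the ionisation-initiated class, EC 4.2.3.120), MgCl2, HEPES buffer pH 7.2, DTT, pentane overlay, 30 °C; AgNO3–SiO2 filtration
Reagents that add atoms: none
Why: The cyclase binds the diphosphate through its divalent magnesium cluster, ionises it, returns the anion to C3 to give enzyme-bound (3S)-linalyl diphosphate 3 and re-ionises the cisoid rotamer; C1 of the allyl cation is then attacked by C6 of the 6,7-alkene, which closes the six-membered ring (cation–alkene cyclisation, attacked alkene exocyclic to the new ring, Markovnikov at the gem-dimethyl terminus) and makes the bond between the later CH2 bridge and the remote bridgehead in cation 4. The tertiary cation C7 then adds to C2 of the ring alkene (four-membered ring, Markovnikov, new cation at C3 in 5), and loss of a proton from the C10 methyl gives the exocyclic alkene of 6. The closest known reaction type is the native conversion of geranyl diphosphate into bicyclic monoterpenes by pinene synthases; no small Brønsted or Lewis acid does this, because in solution cation 4 only loses a proton or is trapped by solvent. The stereocentre at C6 (bridgehead C5 of 6) is set by the enzyme, which folds the achiral chain in the helical conformer leading through (3S)-3 to (4S)-4; the second bridgehead (geranyl C2, C1 of 6) follows because the one-carbon bridge can only span the ring cis. The step needs 1,6- rather than 1,7-closure, cyclobutane closure in preference to deprotonation of 4, and exocyclic in preference to endocyclic proton loss: the first is secured in the substrate by the head-to-tail spacing of the allylic diphosphate carbon and the trisubstituted alkene, the other two by the active-site contour of a β-pinene-selective synthase.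

Step 3
Reactants: 7 phloroglucinol (benzene-1,3,5-triol); 8 3-methylbut-2-enoic acid
Product: 9 5,7-dihydroxy-2,2-dimethylchroman-4-one
Conditions: P2O5, MeSO3H, 70 °C
Reagents that add atoms: none
Why: Friedel–Crafts acylation of the symmetric triol followed by intramolecular oxa-Michael addition of the adjacent phenol should give the chromanone unambiguously; the new ring is the temporary mask that carries the five carbons of the later 3-methylbutanoyl group and blocks one of the two oxygens ortho to the ketone.

Step 4
Reactants: 9 5,7-dihydroxy-2,2-dimethylchroman-4-one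
Product: 10 8-[(dimethylamino)methyl]-5,7-dihydroxy-2,2-dimethylchroman-4-one
Conditions: aq. CH2O (1 equiv), aq. Me2NH, EtOH, rt; chromatography
Reagents that add atoms: formaldehyde, C=O; dimethylamine, CNC
Why: Mannich aminomethylation of the electron-rich ring is expected to prefer C8 (between the free 7-OH and the ether O1, para to the chelated 5-OH), as in 5,7-dihydroxychromones, and one equivalent of iminium ion limits double substitution.

Step 5
Reactants: 10 8-[(dimethylamino)methyl]-5,7-dihydroxy-2,2-dimethylchroman-4-one (slight excess); 6 (−)-β-pinene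
Product: 12 (1'R,2'R,5'S)-5-hydroxy-2,2,6',6'-tetramethyl-2,3,9,10-tetrahydro-4H-spiro[pyrano[2,3-f]chromene-8,2'-bicyclo[3.1.1]heptan]-4-one, via quinone methide 11 (not isolated)
Conditions: toluene, 110 °C, slow N2 stream
Reagents that add atoms: none
Why: Thermal loss of dimethylamine from the vinylogous-acid Mannich base should give the acyl-activated o-quinone methide 11, which adds to the exocyclic alkene of 6 in an inverse-electron-demand hetero-Diels–Alder reaction (terminal CH2 to the methide carbon, O to the tertiary C2); because C8 is flanked by the ether O1, only the 7-oxygen can be the heterodiene oxygen, and the spiro centre is set by approach to the alkene face on the side of the CH2 bridge, away from the gem-dimethyl bridge, as in hydroboration or epoxidation of β-pinene.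

Step 6
Reactants: 12 spiro pyranochromanone adduct
Product: 14 1-[(1R,2R,5S)-5',7'-dihydroxy-6,6-dimethyl-3',4'-dihydrospiro[bicyclo[3.1.1]heptane-2,2'-chromen]-6'-yl]-3-methylbutan-1-one, via enone 13 (not isolated)
Conditions: H2 (3 atm), 10% Pd/C, KOH, EtOH–H2O, rt to 40 °C; then aq. NH4Cl
Reagents that add atoms: none
Why: In alkali the chroman-4-one should be in E1cB (retro-oxa-Michael) equilibrium with the phenoxide of the 3-methylbut-2-enoyl ketone 13 (the ring–chain equilibrium behind Wessely–Moser-type isomerisations), whose C=C bond is hydrogenated irreversibly over Pd/C as in the alkaline hydrogenation of flavanones to dihydrochalcones; the chelated aryl ketone, the chroman ether and the cyclobutane should be inert and no stereocentre is touched.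

Step 7
Reactants: 14 deformyl precursor
Product: 16 euglobal G3 [(1R,2R,5S)-5',7'-dihydroxy-6,6-dimethyl-6'-(3-methylbutanoyl)-3',4'-dihydrospiro[bicyclo[3.1.1]heptane-2,2'-chromene]-8'-carbaldehyde], via iminium chloride 15 (not isolated)
Conditions: POCl3, DMF, EtOAc, 0 °C to rt; then aq. NaOAc, rt
Reagents that add atoms: N,N-dimethylformamide, CN(C)C=O; water, O
Why: Vilsmeier–Haack formylation should occur at the only free ring position (C8', ortho to the 7'-OH and the ring oxygen, para to the 5'-OH), as in the formylation of acylphloroglucinols, and buffered hydrolysis of iminium 15 limits acid contact of the tertiary alkyl aryl ether.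

**Compound list**

1 | geranyl chloride, (2E)-1-chloro-3,7-dimethylocta-2,6-diene | CC(C)=CCC/C(C)=C/CCl | starting material
2 | geranyl diphosphate trisammonium salt (2E) | CC(C)=CCC/C(C)=C/COP(=O)([O-])OP(=O)([O-])[O-].[NH4+].[NH4+].[NH4+] | intermediate
3 | (3S)-linalyl diphosphate, enzyme-bound trianion | C=C[C@](C)(CCC=C(C)C)OP(=O)([O-])OP(=O)([O-])[O-] | intermediate
4 | (4S)-α-terpinyl cation, (4S)-p-menth-1-en-8-yl cation | CC1=CC[C@H](CC1)[C+](C)C | intermediate
5 | (1S,5S)-pin-2-yl cation | C[C+]1CC[C@H]2C[C@@H]1C2(C)C | intermediate
6 | (−)-β-pinene, (1S,5S)-6,6-dimethyl-2-methylidenebicyclo[3.1.1]heptane | C=C1CC[C@H]2C[C@@H]1C2(C)C | intermediate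
7 | phloroglucinol, benzene-1,3,5-triol | Oc1cc(O)cc(O)c1 | starting material
8 | 3-methylbut-2-enoic acid | CC(C)=CC(=O)O | starting material
9 | 5,7-dihydroxy-2,2-dimethylchroman-4-one | CC1(C)CC(=O)c2c(O)cc(O)cc2O1 | intermediate
10 | 8-[(dimethylamino)methyl]-5,7-dihydroxy-2,2-dimethylchroman-4-one | CC1(C)CC(=O)c2c(O)cc(O)c(CN(C)C)c2O1 | intermediate
11 | 5-hydroxy-2,2-dimethyl-8-methylidene-2,3-dihydrochromene-4,7-dione (o-quinone methide) | CC1(C)CC(=O)C2=C(O1)C(=C)C(=O)C=C2O | intermediate
12 | (1'R,2'R,5'S)-5-hydroxy-2,2,6',6'-tetramethyl-2,3,9,10-tetrahydro-4H-spiro[pyrano[2,3-f]chromene-8,2'-bicyclo[3.1.1]heptan]-4-one; the dihydropyran bridges the former 7-O and C8 of the chromanone, O on the face of the CH2 bridge | CC1(C)CC(=O)c2c(O)cc3c(c2O1)CC[C@@]4(CC[C@H]5C[C@@H]4C5(C)C)O3 | intermediate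
13 | 1-[(1R,2R,5S)-5',7'-dihydroxy-6,6-dimethyl-3',4'-dihydrospiro[bicyclo[3.1.1]heptane-2,2'-chromen]-6'-yl]-3-methylbut-2-en-1-one (phenoxide in the flask) | CC(C)=CC(=O)c1c(O)cc2c(c1O)CC[C@@]1(CC[C@H]3C[C@@H]1C3(C)C)O2 | intermediate
14 | 1-[(1R,2R,5S)-5',7'-dihydroxy-6,6-dimethyl-3',4'-dihydrospiro[bicyclo[3.1.1]heptane-2,2'-chromen]-6'-yl]-3-methylbutan-1-one | CC(C)CC(=O)c1c(O)cc2c(c1O)CC[C@@]1(CC[C@H]3C[C@@H]1C3(C)C)O2 | intermediate
15 | N-{[(1R,2R,5S)-5',7'-dihydroxy-6,6-dimethyl-6'-(3-methylbutanoyl)-3',4'-dihydrospiro[bicyclo[3.1.1]heptane-2,2'-chromen]-8'-yl]methylidene}-N-methylmethanaminium chloride | CC(C)CC(=O)c1c(O)c(C=[N+](C)C)c2c(c1O)CC[C@@]1(CC[C@H]3C[C@@H]1C3(C)C)O2.[Cl-] | intermediate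
16 | euglobal G3, (1R,2R,5S)-5',7'-dihydroxy-6,6-dimethyl-6'-(3-methylbutanoyl)-3',4'-dihydrospiro[bicyclo[3.1.1]heptane-2,2'-chromene]-8'-carbaldehyde | CC(C)CC(=O)c1c(O)c(C=O)c2c(c1O)CC[C@@]1(CC[C@H]3C[C@@H]1C3(C)C)O2 | target

**Totals**

Total step count: 7. Longest linear sequence: 5 steps (7/8 → 9 → 10 → 12 → 14 → 16; the terpene branch 1 → 2 → 6 → 12 → 14 → 16 is equally long).

**Steps most likely to fail**

Step 6. The ring opening may be too slow or too unfavourable to feed the hydrogenation, or the opened enone may be hydrated and cleaved by retro-aldol reaction in the alkali. The fallback gives up the mask and sets out from 7. Friedel–Crafts acylation with 3-methylbutanoyl chloride (AlCl3, PhNO2–CH2Cl2) should give 3-methyl-1-(2,4,6-trihydroxyphenyl)butan-1-one F1. Mannich reaction (aq. CH2O, Me2NH, EtOH) should give the mono-Mannich base 1-{3-[(dimethylamino)methyl]-2,4,6-trihydroxyphenyl}-3-methylbutan-1-one F2. Heating F2 with 6 in toluene generates the o-quinone methide 2-hydroxy-6-methylidene-4-(3-methylbutanoyl)cyclohexa-2,4-diene-1,5-dione-type tautomer F3, whose hetero-Diels–Alder reaction should give 14 together with its regioisomer, the 8'-acyl chroman F4. The two are separated by chromatography, and the route is rejoined at 14. The cost is loss of material to the regioisomer.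

Step 2. Turnover may be slow or product-inhibited on a preparative scale, the volatile hydrocarbon may be lost, and proton loss may occur toward the ring. The fallback sets out from 2 and uses a more robust, less product-specific (−)-pinene synthase under the same buffer conditions; the same two ring closures then end mainly in (−)-α-pinene F5, mixed with some 6. The whole hydrocarbon mixture is metalated at the allylic position (n-BuLi/KOt-Bu, hexane), since both isomers give the same allyl anion. Trapping with B(OMe)3 should give dimethyl myrtenylboronate F6, and protonolysis with allylic transposition (the known contrathermodynamic isomerisation of α- to β-pinene) returns the route at 6.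

Step 4. Site selectivity of the aminomethylation may be poor (C6 against C8), or double substitution may occur. The fallback sets out from 9 and carries the regioisomeric mixture forward instead of separating it. The 6-aminomethyl isomer 6-[(dimethylamino)methyl]-5,7-dihydroxy-2,2-dimethylchroman-4-one F7 gives under the conditions of step 5 the o-quinone methide F8. Its 5-OH is locked in the chelate with the C4 carbonyl, so the heterodiene oxygen is again the 7-oxygen. Cycloaddition with 6 should then give the linear spiro adduct F9. Under the conditions of step 6, 12 and F9 open to the same ketone, and the route is rejoined at 14.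

**Further compounds**

F1 | step 6 | 3-methyl-1-(2,4,6-trihydroxyphenyl)butan-1-one | CC(C)CC(=O)c1c(O)cc(O)cc1O
F2 | step 6 | 1-{3-[(dimethylamino)methyl]-2,4,6-trihydroxyphenyl}-3-methylbutan-1-one | CC(C)CC(=O)c1c(O)cc(O)c(CN(C)C)c1O
F3 | step 6 | o-quinone methide of F2 (one tautomer) | CC(C)CC(=O)C1=C(O)C(=C)C(=O)C=C1O
F4 | step 6 | 1-[(1R,2R,5S)-5',7'-dihydroxy-6,6-dimethyl-3',4'-dihydrospiro[bicyclo[3.1.1]heptane-2,2'-chromen]-8'-yl]-3-methylbutan-1-one | CC(C)CC(=O)c1c(O)cc(O)c2c1O[C@]1(CC[C@H]3C[C@@H]1C3(C)C)CC2
F5 | step 2 | (−)-α-pinene, (1S,5S)-2,6,6-trimethylbicyclo[3.1.1]hept-2-ene | CC1=CC[C@H]2C[C@@H]1C2(C)C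
F6 | step 2 | dimethyl myrtenylboronate, dimethyl {[(1R,5S)-6,6-dimethylbicyclo[3.1.1]hept-2-en-2-yl]methyl}boronate | COB(OC)CC1=CC[C@H]2C[C@@H]1C2(C)C
F7 | step 4 | 6-[(dimethylamino)methyl]-5,7-dihydroxy-2,2-dimethylchroman-4-one | CC1(C)CC(=O)c2c(O)c(CN(C)C)c(O)cc2O1
F8 | step 4 | 5-hydroxy-2,2-dimethyl-6-methylidene-2,3-dihydrochromene-4,7-dione (o-quinone methide) | CC1(C)CC(=O)C2=C(O)C(=C)C(=O)C=C2O1
F9 | step 4 | (1'R,2'R,5'S)-5-hydroxy-2,2,6',6'-tetramethyl-2,3,6,7-tetrahydro-4H-spiro[pyrano[3,2-g]chromene-8,2'-bicyclo[3.1.1]heptan]-4-one, linear isomer of 12 | CC1(C)CC(=O)c2c(O)c3CC[C@@]4(CC[C@H]5C[C@@H]4C5(C)C)Oc3cc2O1
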